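## Structural features

The target is a 2,3-trans dihydroflavonol. A benzene ring A is fused to a pyranone ring C (chroman-4-one), with a 3,4-dihydroxyphenyl ring B on C2, a hydroxyl on C3 and a geranyl ether on O7; C5 is unsubstituted. The two stereocentres C2 (R) and C3 (R) are neighbours: C2 is a benzylic ether carbon, C3 a carbinol α to the C4 ketone, and their substituents are trans (both equatorial). Three groups are fragile. The free catechol is oxidised in base and air. The α-ketol has an acidic C3–H, which opens the way to epimerisation, to ring opening at O1–C2 by β-elimination and to dehydrogenation to the flavonol. The allylic aryl ether with its two trisubstituted alkenes does not tolerate acid, hydrogen, electrophilic oxidants or carbenes. The real difficulty is the absolute configuration at C2, which every enolisable form of ring C puts at risk, together with the need to tell four phenolic oxygens apart. C3 is less critical, because the trans ketol is the more stable epimer. The key step exploits the C3 carbinol/C4 ketone pair of ring C with C2 bonded to C3: moving C2 back from C3 to C4 turns ring C into a 2-aryl-2,3-dihydrobenzofuran with a hydroxyl and a formyl group on the same carbon. The C2 stereocentre of that ring can be set by asymmetric carbene C–H insertion.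

## Logic of the disconnections

17 ⇒ 16. The two catechol O–H bonds are traced back to aryl O–Si bonds. A free catechol would not survive the carbene, enolate and oxidation chemistry and would compete for the C10 chain. Silyl ethers are the one mask that leaves without acid, base or hydrogen. The forward step must be buffered so that C3 is not epimerised and the allylic ether is not attacked.

16 ⇒ 14 + 15. The O7–C1′ bond of the allylic ether is cut. The two alkenes of the chain are incompatible with a metal carbene, with hydrogenolysis and with a Lewis acid, so the chain is attached after all three. This takes ten carbons off in one step and leaves a ring A phenol. The forward step must alkylate the 7-hydroxyl only, without enolising C3 or opening ring C.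

14 ⇒ 13. The 7-O–H bond is traced back to an O–CH2Ar ether. The arylmethyl group chosen is the same 3,4-bis(silyloxy)benzyl group that the other ring A oxygen needs for ring formation, so the two phenols of 5 never have to be told apart. The forward hydrogenolysis must spare the cyclic benzylic C2–O1 bond and the ketone.

13 ⇒ 12 (key). The C2–C3 bond of ring C is cut and C2 is joined to C4 instead; C4 becomes a tertiary carbinol and C3 a formyl group. The ketol with C2 on the carbinol carbon is the product pattern of a 1,2-shift. The cut trades a six-membered ring with two stereocentres for a five-membered ring whose only independent stereocentre is C2. The forward step demands that C2 migrates in preference to the ring A carbon, with retention, to one face of the formyl group, and that the C2–O1 bond does not ionise.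

12 ⇒ 11 ⇒ 10. No skeletal bond is cut; only the oxidation level of the exocyclic carbon changes (aldehyde ⇐ primary alcohol ⇐ methyl ester). 12 is prone to hydration and rearrangement, so it is made immediately before use, whereas 10 is robust. The forward steps need a hydride that spares aryl silyl ethers and an oxidation that stops at the aldehyde and does not cleave the glycol.

10 ⇒ 8 (through 9). The C3–OH bond is cut. A tertiary alcohol α to an ester is the mark of an enolate oxidation. The planar enolate 9 erases C3, so any cis/trans mixture of 8 converges, and the quaternary centre disappears from the problem. The oxidant must come from the face away from the C2 aryl group, and the enolate must not expel the ring oxygen.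

8 ⇒ 7. The C2–C3 bond of the dihydrofuran ring is cut. C3 and the benzylic C2 are the two ends of a 1,5 C–H insertion by a carbene at C3. The ring and the C2 stereocentre then come from an achiral, open-chain diazo ester. The forward step needs a chiral dirhodium catalyst that chooses between the two enantiotopic benzylic hydrogens.

7 ⇒ 6. The C=N2 bond is cut (diazo transfer to the activated methylene), leaving a plain arylacetate. The base must be strong enough for an electron-rich arylacetate and harmless to aryl silyl ethers.

6 ⇒ 5 + 3 (two equivalents). Both ArO–CH2 bonds are cut. Because the two ethers are identical, both phenols are alkylated in one operation. The etherification must run without carbonate or hydroxide.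

5 ⇒ 4 and 3 ⇒ 2 ⇒ 1. The ester C–O bond, the benzylic C–H bond (from the aldehyde) and the two O–Si bonds are cut. This reaches the purchased materials 4 and 1 through routine steps.

## Other disconnections considered

Alternative 1: The C3–O and C4–O bonds are cut, which leads back to the flav-3-ene A1. In the forward direction dimethyldioxirane would add oxygen to the C3=C4 bond on the face away from the C2 aryl group and give the anti epoxide A2. Opening at the benzylic C4 and oxidation of C4 to the ketone level would then have to follow.
- In its favour: dioxirane epoxidation is a well-understood reaction class, and ring C is six-membered from the start, so no skeletal change is needed. On predictability of the skeleton the alternative is the better plan. A1 should also be reachable in fewer steps than 12, so on step economy it is likely better as well.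
- Against it here: the only stereocentre of A1 is allylic, benzylic and oxygen-bearing, and 2H-chromenes open reversibly by a 6π electrocyclic process, which threatens its configuration. The C4–O bond of A2 is activated by both ring A oxygens and should ionise very easily. The C2 aryl group is remote from C4, so the facial bias is modest. Two more redox operations follow the key step.
- Comparison: both plans relay the configuration of C2 to C3, and both can correct C3 afterwards by equilibration to the trans ketol (equal). Both must postpone the geranyl group, since the dioxirane would attack its alkenes (equal). The chosen plan keeps C2 in a saturated, configurationally robust ether until the ring expansion, whereas the alternative carries it in a labile allylic ether.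

Alternative 2: The C3–C4 bond is cut, which leads back to the dialdehyde A3. In A3 an α-aryloxy aldehyde (future C2 and C3) is tethered through O1 to the ring A aldehyde (future C4). In the forward direction SmI2, a divalent samarium reagent, would transfer an electron to the aromatic aldehyde, and the resulting carbon radical would add to the second formyl group. Trivalent samarium bridges the two oxygens, so ring C should close as the cis 3,4-diol A4. Oxidation of the benzylic C4 hydroxyl would then lead to 16.
- In its favour: the key step makes a C–C bond, the ring and two stereocentres at once, which is more construction than the chosen key step achieves (better). The reagent tolerates alkenes, so the geranyl group can be present from the start and the arylmethyl protection of O7 falls away (better; the step count is probably somewhat lower).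
- Against it here: the stereocentre of A3 lies between an aryl group and a formyl group and should racemise very easily, and no simple enantioselective access to it is evident. α-Oxygenated carbonyl compounds are cleaved reductively by the same reagent, so loss of the C2–O1 bond competes with ring closure. The chelate fixes the 3,4-relationship but not the 2,3-relationship. The C4 hydroxyl must then be oxidised next to the C3 hydroxyl.
- Comparison: both plans rely on a metal chelate of two oxygens for stereocontrol, and both can finally equilibrate C3 to trans at the ketol stage (equal). The chosen plan fixes C2 early in a stable ring and never exposes it to enolisation, which is where the alternative is weakest.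

Alternative 3: The O1–C2 and C3–C4 bonds are cut, which leads back to the salicyl alcohol A5 and the (E)-styrylboronate A6. In the forward direction a chiral phosphoric acid would dehydrate A5 to the ortho-quinone methide A7. A7 would take up A6 in a [4+2] cycloaddition, oxygen bonding to the benzylic carbon, to give the 2,3-trans 3-boryl chromane A8. Oxidation of the C–B bond with retention and then oxidation of the C4 methylene to the ketone would follow.
- In its favour: it is the most convergent of the four plans. Two bonds, ring C and both stereocentres form in one catalytic step from two achiral fragments (better than the chosen plan). The trans relationship is inherited from the alkene geometry and does not depend on a chelate (equal or better).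
- Against it here: A7 carries no substituent on its methylene carbon and is short-lived, and the catalyst must steer a dienophile that offers it no hydrogen-bond donor. The electron-rich styrene may react stepwise through a benzylic cation, which would loosen the trans specificity. C4 arrives as a methylene group that must be oxidised late, next to the second benzylic position C2, which costs protection and redox steps.
- Comparison: a vinylboronate as the 2π partner of an acid-generated quinone methide is itself at the edge of known chemistry, so on precedent the alternative is no safer than the chosen plan (equal). The late C4 oxidation should bring the total to about that of the chosen plan (equal on step economy).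

Key step: step 10

Remark on the chemistry (assumption): step 6 needs the catalyst antipode that selects the benzylic hydrogen leading to (2S)-8; this is taken to be Rh2(R-PTTL)4 (PTTL = N-phthaloyl-tert-leucinate), and if the sense of induction on this substrate is the other one, Rh2(S-PTTL)4 is used with no other change. TBS = tert-butyldimethylsilyl, TBSO = tert-butyldimethylsilyloxy.

## Route

Step 1
Reactants: 1 3,4-dihydroxybenzaldehyde
Product: 2 3,4-bis(TBSO)benzaldehyde
Conditions: TBSCl (2.4 equiv), imidazole (5 equiv), DMF, 0 °C to rt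
Reagents that add atoms: tert-butyldimethylsilyl chloride, CC(C)(C)[Si](C)(C)Cl
Why: Standard silylation of both phenols; silyl ethers are chosen because they can be removed at the end without acid, base or hydrogen.

Step 2
Reactants: 2 3,4-bis(TBSO)benzaldehyde
Product: 3 [3,4-bis(TBSO)phenyl]methanol
Conditions: NaBH4, THF/MeOH, 0 °C
Reagents that add atoms: none
Why: Borohydride reduction of the aldehyde; the aryl silyl ethers tolerate the short exposure at 0 °C.

Step 3
Reactants: 4 2,4-dihydroxyphenylacetic acid
Product: 5 methyl 2-(2,4-dihydroxyphenyl)acetate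
Conditions: MeOH, H2SO4 (cat.), reflux
Reagents that add atoms: methanol, CO
Why: Fischer esterification; in excess methanol the open hydroxy ester is favoured over the benzofuranone lactone.

Step 4
Reactants: 5 methyl 2-(2,4-dihydroxyphenyl)acetate; 3 [3,4-bis(TBSO)phenyl]methanol (2.4 equiv)
Product: 6 methyl 2-{2,4-bis[3,4-bis(TBSO)benzyloxy]phenyl}acetate
Conditions: PPh3, DIAD, THF, 0 °C to rt
Reagents that add atoms: none
Why: Double Mitsunobu etherification: both phenols are acidic enough to protonate the betaine, and the primary benzylic alcohol is displaced as its oxyphosphonium salt. Using the same arylmethyl group on both oxygens removes any need to differentiate the two phenols and avoids the base to which aryl silyl ethers are sensitive.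

Step 5
Reactants: 6 methyl 2-{2,4-bis[3,4-bis(TBSO)benzyloxy]phenyl}acetate
Product: 7 methyl 2-{2,4-bis[3,4-bis(TBSO)benzyloxy]phenyl}-2-diazoacetate
Conditions: p-ABSA, DBU, dry MeCN, 0 °C to rt
Reagents that add atoms: 4-acetamidobenzenesulfonyl azide (p-ABSA), CC(=O)Nc1ccc(cc1)S(=O)(=O)N=[N+]=[N-]
Why: Regitz diazo transfer to the arylacetate; DBU deprotonates the benzylic ester and the sulfonyl azide delivers N2, and the dry medium keeps the aryl silyl ethers intact.

Step 6
Reactants: 7 methyl 2-{2,4-bis[3,4-bis(TBSO)benzyloxy]phenyl}-2-diazoacetate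
Product: 8 methyl (2S,3R)-6-[3,4-bis(TBSO)benzyloxy]-2-[3,4-bis(TBSO)phenyl]-2,3-dihydro-1-benzofuran-3-carboxylate (2,3-cis)
Conditions: Rh2(R-PTTL)4 (2 mol %), toluene, −60 °C, slow addition of 7
Reagents that add atoms: none
Why: Intramolecular 1,5 C–H insertion of the donor/acceptor rhodium carbene into the benzylic C–H bond of the ortho ether, a known enantioselective entry to cis-2-aryl-2,3-dihydrobenzofuran-3-carboxylates. The chiral carboxylate ligands choose one of the two enantiotopic benzylic hydrogens and so set C2; the para ether cannot reach the carbene, and the C3 configuration does not matter because step 7 erases it.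

Step 7
Reactants: 8 methyl (2S,3R)-6-[3,4-bis(TBSO)benzyloxy]-2-[3,4-bis(TBSO)phenyl]-2,3-dihydro-1-benzofuran-3-carboxylate
Product: 10 methyl (2R,3S)-6-[3,4-bis(TBSO)benzyloxy]-2-[3,4-bis(TBSO)phenyl]-3-hydroxy-2,3-dihydro-1-benzofuran-3-carboxylate, via potassium ester enolate 9 (not isolated)
Conditions: KN(SiMe3)2, THF, −78 °C; then 2-(phenylsulfonyl)-3-phenyloxaziridine, −78 °C; AcOH
Reagents that add atoms: 2-(phenylsulfonyl)-3-phenyloxaziridine, O=S(=O)(c1ccccc1)N1OC1c1ccccc1
Why: Enolate oxidation with an N-sulfonyloxaziridine: the enolate is planar at C3 and the oxidant approaches the face away from the C2 aryl group, so the hydroxyl ends up trans to the aryl group and the ester cis (3S). β-Elimination of the ring oxygen should be slow because the C2–O1 bond lies in the nodal plane of the enolate (a retro 5-endo process).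

Step 8
Reactants: 10 methyl (2R,3S)-6-[3,4-bis(TBSO)benzyloxy]-2-[3,4-bis(TBSO)phenyl]-3-hydroxy-2,3-dihydro-1-benzofuran-3-carboxylate
Product: 11 (2R,3R)-6-[3,4-bis(TBSO)benzyloxy]-2-[3,4-bis(TBSO)phenyl]-3-(hydroxymethyl)-2,3-dihydro-1-benzofuran-3-ol
Conditions: LiBH4, THF/MeOH, 0 °C to rt
Reagents that add atoms: none
Why: LiBH4 reduces the α-hydroxy ester to the primary alcohol with assistance from the neighbouring hydroxyl and leaves aryl silyl ethers and arylmethyl ethers alone; the change of descriptor at C3 is a priority effect only.

Step 9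
Reactants: 11 (2R,3R)-6-[3,4-bis(TBSO)benzyloxy]-2-[3,4-bis(TBSO)phenyl]-3-(hydroxymethyl)-2,3-dihydro-1-benzofuran-3-ol
Product: 12 (2R,3S)-6-[3,4-bis(TBSO)benzyloxy]-2-[3,4-bis(TBSO)phenyl]-3-hydroxy-2,3-dihydro-1-benzofuran-3-carbaldehyde
Conditions: SO3·pyridine, DMSO, iPr2NEt, CH2Cl2, 0 °C; crude product used at once
Reagents that add atoms: none
Why: Parikh–Doering oxidation stops at the aldehyde, leaves the tertiary alcohol alone and does not cleave the glycol; the aldehyde has no α-hydrogen, so it cannot epimerise.

Step 10
Reactants: 12 (2R,3S)-6-[3,4-bis(TBSO)benzyloxy]-2-[3,4-bis(TBSO)phenyl]-3-hydroxy-2,3-dihydro-1-benzofuran-3-carbaldehyde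
Product: 13 (2R,3R)-7-[3,4-bis(TBSO)benzyloxy]-2-[3,4-bis(TBSO)phenyl]-3-hydroxychroman-4-one
Conditions: Zn(OTf)2 (0.3 equiv), 2,6-di-tert-butyl-4-methylpyridine (0.3 equiv), 4 Å MS, CH2Cl2, 0 °C to rt
Reagents that add atoms: none
Why: Proposed new method: the step is an α-ketol (acyloin) rearrangement, the closest known type being the ring-expanding shift of 1-hydroxycycloalkanecarbaldehydes and other tertiary α-hydroxy aldehydes, here applied to a 3-hydroxy-2,3-dihydrobenzofuran-3-carbaldehyde; divalent zinc binds the carbinol and formyl oxygens of 12 in a five-membered chelate, the formyl carbon becomes electrophilic, and the C3–C2 σ bond, held about 30° from the normal of the carbonyl plane, shifts to the formyl carbon while the carbinol carbon becomes the ketone. Ring C is closed by this 1,2-shift as a five- to six-membered ring expansion, the formyl carbon being inserted between C2 and the old carbinol carbon (which becomes C4). C2 migrates suprafacially with retention, so its configuration from step 6 is carried over unchanged. The new C3 centre is controlled by the chelate: with the two oxygens syn-periplanar, C2 lies over the Re face of the formyl group, and bonding there gives the 3R carbinol, that is the 2,3-trans ketol; the 3S carbinol of 12 (hydroxyl anti to the aryl group, from step 7) is what places C2 on that face. The selectivity needed is migration of C2 and not of the ring A carbon C3a: C2 is a secondary benzylic carbon bearing oxygen and should migrate readily, and its shift leaves the electron-rich ring on the carbinol carbon, where it stabilises the developing oxocarbenium and ends up conjugated with the new ketone, whereas the aryl shift would lead to a non-conjugated chroman-3-one. The driving force is the change from a tertiary hydroxy aldehyde on a five-membered ring to a conjugated aryl ketone in a six-membered ring. The hindered pyridine takes up any triflic acid, so that the silyl ethers and the benzylic C2–O1 bond are not ionised. Should some 2,3-cis ketol form through the non-chelated rotamer, it can equilibrate at C3 to the more stable diequatorial trans isomer.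

Step 11
Reactants: 13 (2R,3R)-7-[3,4-bis(TBSO)benzyloxy]-2-[3,4-bis(TBSO)phenyl]-3-hydroxychroman-4-one
Product: 14 (2R,3R)-2-[3,4-bis(TBSO)phenyl]-3,7-dihydroxychroman-4-one
Conditions: H2 (1 atm), Pd/C (10%), EtOAc, rt
Reagents that add atoms: none
Why: Hydrogenolysis of the primary arylmethyl aryl ether on palladium; the cyclic secondary benzylic C2–O1 bond and the deactivated aryl ketone react far more slowly, as is usual for benzyl-protected flavanones, and no alkene is present yet.

Step 12
Reactants: 14 (2R,3R)-2-[3,4-bis(TBSO)phenyl]-3,7-dihydroxychroman-4-one; 15 geraniol, (2E)-3,7-dimethylocta-2,6-dien-1-ol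
Product: 16 (2R,3R)-2-[3,4-bis(TBSO)phenyl]-7-{[(2E)-3,7-dimethylocta-2,6-dien-1-yl]oxy}-3-hydroxychroman-4-one
Conditions: PPh3, DIAD, THF, 0 °C to rt
Reagents that add atoms: none
Why: Mitsunobu etherification: the 7-hydroxyl, para to the ketone, is by far the most acidic hydroxyl, and the primary allylic alcohol is the one activated, so the chain goes to O7 under neutral conditions that neither enolise C3 nor open ring C. SN2 displacement at the primary carbon leaves the E double bond in place.

Step 13
Reactants: 16 (2R,3R)-2-[3,4-bis(TBSO)phenyl]-7-{[(2E)-3,7-dimethylocta-2,6-dien-1-yl]oxy}-3-hydroxychroman-4-one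
Product: 17 (2R,3R)-2-(3,4-dihydroxyphenyl)-7-{[(2E)-3,7-dimethylocta-2,6-dien-1-yl]oxy}-3-hydroxychroman-4-one (CNP0508026.1)
Conditions: Bu4NF, AcOH, THF, 0 °C
Reagents that add atoms: none
Why: Fluoride cleaves the two aryl silyl ethers; acetic acid buffers the phenoxides, so the catechol is not oxidised, C3 is not epimerised and the allylic ether sees no strong acid.

## Compound list

1 | 3,4-dihydroxybenzaldehyde | O=Cc1ccc(O)c(O)c1 | starting material
2 | 3,4-bis(TBSO)benzaldehyde | O=Cc1ccc(O[Si](C)(C)C(C)(C)C)c(O[Si](C)(C)C(C)(C)C)c1 | intermediate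
3 | [3,4-bis(TBSO)phenyl]methanol | OCc1ccc(O[Si](C)(C)C(C)(C)C)c(O[Si](C)(C)C(C)(C)C)c1 | intermediate
4 | 2,4-dihydroxyphenylacetic acid | OC(=O)Cc1ccc(O)cc1O | starting material
5 | methyl 2-(2,4-dihydroxyphenyl)acetate | COC(=O)Cc1ccc(O)cc1O | intermediate
6 | methyl 2-{2,4-bis[3,4-bis(TBSO)benzyloxy]phenyl}acetate | COC(=O)Cc1ccc(OCc2ccc(O[Si](C)(C)C(C)(C)C)c(O[Si](C)(C)C(C)(C)C)c2)cc1OCc1ccc(O[Si](C)(C)C(C)(C)C)c(O[Si](C)(C)C(C)(C)C)c1 | intermediate
7 | methyl 2-{2,4-bis[3,4-bis(TBSO)benzyloxy]phenyl}-2-diazoacetate | COC(=O)C(=[N+]=[N-])c1ccc(OCc2ccc(O[Si](C)(C)C(C)(C)C)c(O[Si](C)(C)C(C)(C)C)c2)cc1OCc1ccc(O[Si](C)(C)C(C)(C)C)c(O[Si](C)(C)C(C)(C)C)c1 | intermediate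
8 | methyl (2S,3R)-6-[3,4-bis(TBSO)benzyloxy]-2-[3,4-bis(TBSO)phenyl]-2,3-dihydro-1-benzofuran-3-carboxylate (2,3-cis) | COC(=O)[C@@H]1c2ccc(OCc3ccc(O[Si](C)(C)C(C)(C)C)c(O[Si](C)(C)C(C)(C)C)c3)cc2O[C@@H]1c1ccc(O[Si](C)(C)C(C)(C)C)c(O[Si](C)(C)C(C)(C)C)c1 | intermediate
9 | potassium ester enolate of 8 (C2 unchanged; enolate geometry not defined; not isolated) | COC([O-])=C1c2ccc(OCc3ccc(O[Si](C)(C)C(C)(C)C)c(O[Si](C)(C)C(C)(C)C)c3)cc2O[C@@H]1c1ccc(O[Si](C)(C)C(C)(C)C)c(O[Si](C)(C)C(C)(C)C)c1.[K+] | intermediate
10 | methyl (2R,3S)-6-[3,4-bis(TBSO)benzyloxy]-2-[3,4-bis(TBSO)phenyl]-3-hydroxy-2,3-dihydro-1-benzofuran-3-carboxylate (hydroxyl trans to the C2 aryl group) | COC(=O)[C@]1(O)c2ccc(OCc3ccc(O[Si](C)(C)C(C)(C)C)c(O[Si](C)(C)C(C)(C)C)c3)cc2O[C@@H]1c1ccc(O[Si](C)(C)C(C)(C)C)c(O[Si](C)(C)C(C)(C)C)c1 | intermediate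
11 | (2R,3R)-6-[3,4-bis(TBSO)benzyloxy]-2-[3,4-bis(TBSO)phenyl]-3-(hydroxymethyl)-2,3-dihydro-1-benzofuran-3-ol | OC[C@]1(O)c2ccc(OCc3ccc(O[Si](C)(C)C(C)(C)C)c(O[Si](C)(C)C(C)(C)C)c3)cc2O[C@@H]1c1ccc(O[Si](C)(C)C(C)(C)C)c(O[Si](C)(C)C(C)(C)C)c1 | intermediate
12 | (2R,3S)-6-[3,4-bis(TBSO)benzyloxy]-2-[3,4-bis(TBSO)phenyl]-3-hydroxy-2,3-dihydro-1-benzofuran-3-carbaldehyde | O=C[C@]1(O)c2ccc(OCc3ccc(O[Si](C)(C)C(C)(C)C)c(O[Si](C)(C)C(C)(C)C)c3)cc2O[C@@H]1c1ccc(O[Si](C)(C)C(C)(C)C)c(O[Si](C)(C)C(C)(C)C)c1 | intermediate
13 | (2R,3R)-7-[3,4-bis(TBSO)benzyloxy]-2-[3,4-bis(TBSO)phenyl]-3-hydroxychroman-4-one | CC(C)(C)[Si](C)(C)Oc1ccc(COc2ccc3c(c2)O[C@H](c2ccc(O[Si](C)(C)C(C)(C)C)c(O[Si](C)(C)C(C)(C)C)c2)[C@@H](O)C3=O)cc1O[Si](C)(C)C(C)(C)C | intermediate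
14 | (2R,3R)-2-[3,4-bis(TBSO)phenyl]-3,7-dihydroxychroman-4-one | Oc1ccc2c(c1)O[C@H](c1ccc(O[Si](C)(C)C(C)(C)C)c(O[Si](C)(C)C(C)(C)C)c1)[C@@H](O)C2=O | intermediate
15 | geraniol, (2E)-3,7-dimethylocta-2,6-dien-1-ol | CC(C)=CCC/C(C)=C/CO | starting material
16 | (2R,3R)-2-[3,4-bis(TBSO)phenyl]-7-{[(2E)-3,7-dimethylocta-2,6-dien-1-yl]oxy}-3-hydroxychroman-4-one | CC(C)=CCC/C(C)=C/COc1ccc2c(c1)O[C@H](c1ccc(O[Si](C)(C)C(C)(C)C)c(O[Si](C)(C)C(C)(C)C)c1)[C@@H](O)C2=O | intermediate
17 | (2R,3R)-2-(3,4-dihydroxyphenyl)-7-{[(2E)-3,7-dimethylocta-2,6-dien-1-yl]oxy}-3-hydroxychroman-4-one | CC(C)=CCC/C(C)=C/COc1ccc2c(c1)O[C@H](c1ccc(O)c(O)c1)[C@@H](O)C2=O | target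

## Step count and least certain steps

Total step count: 13. Longest linear sequence: 12 steps (from 1 through steps 1, 2 and 4 to 13); the branch from 4 is 11 steps.

Step 10 (key step). What may go wrong: migration of the ring A carbon in place of C2, since an aryl group with para and ortho oxygen donors also migrates well; this would lead to the isomeric ketol and, by enolisation toward C2, to erosion of configuration. Further risks are ionisation of the benzylic C2–O1 bond by the Lewis acid, with loss of configuration at C2, and acid-induced loss of the electron-rich arylmethyl ether on O7. Fallback (known chemistry): it sets out from 2 and comes back at 14. Commercial 1-[4-(benzyloxy)-2-hydroxyphenyl]ethan-1-one F1 is protected with MOMCl/iPr2NEt as 1-[4-(benzyloxy)-2-(methoxymethoxy)phenyl]ethan-1-one F2. Aldol addition of its lithium enolate (LiN(SiMe3)2, THF, −78 °C) to 2 gives the racemic β-hydroxy ketone F3, and dehydration with MsCl/Et3N gives the (E)-chalcone F4. Asymmetric epoxidation of the enone (La(OiPr)3, BINOL, Ph3As=O, tert-butyl hydroperoxide, with the BINOL antipode chosen for the 2R,3S epoxide) gives the epoxy ketone F5. Dilute HCl in MeOH/THF removes the methoxymethyl group, and the freed phenol opens the epoxide at the benzylic carbon; C3 keeps the configuration of the epoxide and ring C closes as the trans ketol (2R,3R)-7-(benzyloxy)-2-[3,4-bis(TBSO)phenyl]-3-hydroxychroman-4-one F6. Hydrogenolysis (H2, Pd/C) then gives 14.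

Step 6. What may go wrong: insufficient enantiocontrol, because the very electron-rich arylmethyl ether favours a stepwise hydride-transfer pathway, or induction in the unwanted sense. Fallback: it sets out from 7 and comes back at 10. Decomposition of 7 with achiral Rh2(OAc)4 in CH2Cl2 gives the racemic ester (cis/trans mixture) F7. The conditions of step 7 converge all isomers to the racemic hydroxy ester, that is 10 together with its (2S,3R) enantiomer F8. Preparative chromatography on a chiral stationary phase separates the two and returns 10.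

Step 7. What may go wrong: ring opening by β-elimination of the aryloxide from the enolate, addition of the enolate to the sulfonimine by-product, or incomplete facial selectivity. Fallback: it sets out from 8 and comes back at 12, bypassing steps 7 to 9. Half-reduction of the ester with iBu2AlH (toluene, −78 °C) gives (2S,3R)-6-[3,4-bis(TBSO)benzyloxy]-2-[3,4-bis(TBSO)phenyl]-2,3-dihydro-1-benzofuran-3-carbaldehyde F9. TMSOTf/Et3N converts it into the trimethylsilyl enol ether F10. Dimethyldioxirane (acetone, −40 °C) epoxidises the enol ether on the face away from the C2 aryl group, and the epoxide rearranges with silyl transfer (Rubottom oxidation). A citric acid work-up removes the silyl group and gives 12.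

Step 9. What may go wrong: cleavage of the glycol, hydration or dimerisation of the α-hydroxy aldehyde, or premature unselective rearrangement under the amine base. Fallback: it sets out from 10 and comes back at 12, with no oxidation step. The tertiary hydroxyl is capped with TMSOTf/2,6-lutidine to give the trimethylsilyl ether F11. iBu2AlH at −78 °C stops at the aluminium hemiacetal, which the neighbouring oxygen holds, and gives the α-silyloxy aldehyde F12 on work-up. Citric acid in MeOH removes the silyl group and gives 12.

Step 12. What may go wrong: activation of the 3-hydroxyl (dehydration toward the flavonol or inversion), SN2′ attack giving the tertiary allylic ether, and difficult removal of the phosphine oxide. Fallback: it sets out from 14 and comes back at 16. The 7-hydroxyl, the only hydroxyl acidic enough, is deprotonated with KHCO3 in DMF at 0 °C and alkylated with commercial geranyl bromide, a phenoxide SN2 alkylation in place of the redox condensation. No compound outside the list is made (F0).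

## Further compounds

F1 | step 10 | 1-[4-(benzyloxy)-2-hydroxyphenyl]ethan-1-one | CC(=O)c1ccc(OCc2ccccc2)cc1O
F2 | step 10 | 1-[4-(benzyloxy)-2-(methoxymethoxy)phenyl]ethan-1-one | COCOc1cc(OCc2ccccc2)ccc1C(C)=O
F3 | step 10 | 1-[4-(benzyloxy)-2-(methoxymethoxy)phenyl]-3-[3,4-bis(TBSO)phenyl]-3-hydroxypropan-1-one (racemic) | COCOc1cc(OCc2ccccc2)ccc1C(=O)CC(O)c1ccc(O[Si](C)(C)C(C)(C)C)c(O[Si](C)(C)C(C)(C)C)c1
F4 | step 10 | (2E)-1-[4-(benzyloxy)-2-(methoxymethoxy)phenyl]-3-[3,4-bis(TBSO)phenyl]prop-2-en-1-one | COCOc1cc(OCc2ccccc2)ccc1C(=O)/C=C/c1ccc(O[Si](C)(C)C(C)(C)C)c(O[Si](C)(C)C(C)(C)C)c1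
F5 | step 10 | [4-(benzyloxy)-2-(methoxymethoxy)phenyl]{(2R,3S)-3-[3,4-bis(TBSO)phenyl]oxiran-2-yl}methanone | COCOc1cc(OCc2ccccc2)ccc1C(=O)[C@@H]1O[C@H]1c1ccc(O[Si](C)(C)C(C)(C)C)c(O[Si](C)(C)C(C)(C)C)c1
F6 | step 10 | (2R,3R)-7-(benzyloxy)-2-[3,4-bis(TBSO)phenyl]-3-hydroxychroman-4-one | c1ccccc1COc1ccc2c(c1)O[C@H](c1ccc(O[Si](C)(C)C(C)(C)C)c(O[Si](C)(C)C(C)(C)C)c1)[C@@H](O)C2=O
F7 | step 6 | racemic methyl 6-[3,4-bis(TBSO)benzyloxy]-2-[3,4-bis(TBSO)phenyl]-2,3-dihydro-1-benzofuran-3-carboxylate (cis and trans; no stereodescriptors) | COC(=O)C1c2ccc(OCc3ccc(O[Si](C)(C)C(C)(C)C)c(O[Si](C)(C)C(C)(C)C)c3)cc2OC1c1ccc(O[Si](C)(C)C(C)(C)C)c(O[Si](C)(C)C(C)(C)C)c1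
F8 | step 6 | methyl (2S,3R)-6-[3,4-bis(TBSO)benzyloxy]-2-[3,4-bis(TBSO)phenyl]-3-hydroxy-2,3-dihydro-1-benzofuran-3-carboxylate (enantiomer of 10, formed with 10 as the racemate) | COC(=O)[C@@]1(O)c2ccc(OCc3ccc(O[Si](C)(C)C(C)(C)C)c(O[Si](C)(C)C(C)(C)C)c3)cc2O[C@H]1c1ccc(O[Si](C)(C)C(C)(C)C)c(O[Si](C)(C)C(C)(C)C)c1
F9 | step 7 | (2S,3R)-6-[3,4-bis(TBSO)benzyloxy]-2-[3,4-bis(TBSO)phenyl]-2,3-dihydro-1-benzofuran-3-carbaldehyde | O=C[C@@H]1c2ccc(OCc3ccc(O[Si](C)(C)C(C)(C)C)c(O[Si](C)(C)C(C)(C)C)c3)cc2O[C@@H]1c1ccc(O[Si](C)(C)C(C)(C)C)c(O[Si](C)(C)C(C)(C)C)c1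
F10 | step 7 | (2R)-6-[3,4-bis(TBSO)benzyloxy]-2-[3,4-bis(TBSO)phenyl]-3-[(trimethylsilyloxy)methylidene]-2,3-dihydro-1-benzofuran (enol ether geometry not defined) | C[Si](C)(C)OC=C1c2ccc(OCc3ccc(O[Si](C)(C)C(C)(C)C)c(O[Si](C)(C)C(C)(C)C)c3)cc2O[C@@H]1c1ccc(O[Si](C)(C)C(C)(C)C)c(O[Si](C)(C)C(C)(C)C)c1
F11 | step 9 | methyl (2R,3S)-6-[3,4-bis(TBSO)benzyloxy]-2-[3,4-bis(TBSO)phenyl]-3-(trimethylsilyloxy)-2,3-dihydro-1-benzofuran-3-carboxylate | COC(=O)[C@]1(O[Si](C)(C)C)c2ccc(OCc3ccc(O[Si](C)(C)C(C)(C)C)c(O[Si](C)(C)C(C)(C)C)c3)cc2O[C@@H]1c1ccc(O[Si](C)(C)C(C)(C)C)c(O[Si](C)(C)C(C)(C)C)c1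
F12 | step 9 | (2R,3S)-6-[3,4-bis(TBSO)benzyloxy]-2-[3,4-bis(TBSO)phenyl]-3-(trimethylsilyloxy)-2,3-dihydro-1-benzofuran-3-carbaldehyde | O=C[C@]1(O[Si](C)(C)C)c2ccc(OCc3ccc(O[Si](C)(C)C(C)(C)C)c(O[Si](C)(C)C(C)(C)C)c3)cc2O[C@@H]1c1ccc(O[Si](C)(C)C(C)(C)C)c(O[Si](C)(C)C(C)(C)C)c1
F0 | step 12 | none | none
A1 | alternative 1 | (2S)-7-(benzyloxy)-2-[3,4-bis(TBSO)phenyl]-2H-chromene | c1ccccc1COc1ccc2c(c1)O[C@H](c1ccc(O[Si](C)(C)C(C)(C)C)c(O[Si](C)(C)C(C)(C)C)c1)C=C2
A2 | alternative 1 | (2R)-7-(benzyloxy)-2-[3,4-bis(TBSO)phenyl]-3,4-epoxychromane, epoxide oxygen anti to the C2 aryl group | c1ccccc1COc1ccc2c(c1)O[C@H](c1ccc(O[Si](C)(C)C(C)(C)C)c(O[Si](C)(C)C(C)(C)C)c1)[C@H]1O[C@H]12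
A3 | alternative 2 | (2R)-2-[3,4-bis(TBSO)phenyl]-2-(5-{[(2E)-3,7-dimethylocta-2,6-dien-1-yl]oxy}-2-formylphenoxy)acetaldehyde | CC(C)=CCC/C(C)=C/COc1ccc(C=O)c(c1)O[C@H](c1ccc(O[Si](C)(C)C(C)(C)C)c(O[Si](C)(C)C(C)(C)C)c1)C=O
A4 | alternative 2 | (2R,3S,4S)-2-[3,4-bis(TBSO)phenyl]-7-{[(2E)-3,7-dimethylocta-2,6-dien-1-yl]oxy}chromane-3,4-diol | CC(C)=CCC/C(C)=C/COc1ccc2c(c1)O[C@H](c1ccc(O[Si](C)(C)C(C)(C)C)c(O[Si](C)(C)C(C)(C)C)c1)[C@@H](O)[C@H]2O
A5 | alternative 3 | 5-(benzyloxy)-2-(hydroxymethyl)phenol | OCc1ccc(OCc2ccccc2)cc1O
A6 | alternative 3 | 2-{(E)-2-[3,4-bis(TBSO)phenyl]ethenyl}-4,4,5,5-tetramethyl-1,3,2-dioxaborolane | CC1(C)OB(/C=C/c2ccc(O[Si](C)(C)C(C)(C)C)c(O[Si](C)(C)C(C)(C)C)c2)OC1(C)C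
A7 | alternative 3 | 3-(benzyloxy)-6-methylidenecyclohexa-2,4-dien-1-one | C=C1C=CC(OCc2ccccc2)=CC1=O
A8 | alternative 3 | (2S,3S)-7-(benzyloxy)-2-[3,4-bis(TBSO)phenyl]-3-(4,4,5,5-tetramethyl-1,3,2-dioxaborolan-2-yl)chromane (2,3-trans) | c1ccccc1COc1ccc2c(c1)O[C@H](c1ccc(O[Si](C)(C)C(C)(C)C)c(O[Si](C)(C)C(C)(C)C)c1)[C@@H](B1OC(C)(C)C(C)(C)O1)C2
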